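## Analysis of the target

The target 19 is 5,8-dihydroxy-7-methoxy-6-(3-methylbut-2-enyl)-3-(2,4,5-trimethoxyphenyl)chromen-4-one, an isoflavone. Its benzo ring A is fused to a 4-pyranone ring C, which carries the trimethoxyphenyl ring B at C3. It has no stereocentre and no stereogenic double bond, so the whole problem is regiochemical. Ring A is hexasubstituted: C5 bears a hydroxyl hydrogen-bonded to the C4 carbonyl, C6 the prenyl chain, C7 a methoxyl and C8 a free hydroxyl, with C4a and C8a as fusion atoms. The sensitive elements are the trisubstituted prenyl alkene (protonation leads to chroman formation with O5, and it is lost on hydrogenation), the para-related C5/C8 hydroxyls (a hydroquinone that oxidises easily once both are free) and C2 of the pyranone, where nucleophiles add and open ring C. The difficulty is to place six different substituents on one benzene ring without ambiguity and to tell O7 (methylated) from O5 and O8 (free). The strategy rests on the 1,3-relationship of O5 and O7 across C6. They are read as the two carbonyl oxygens of a β-ketoester chain on C4a whose α-carbon C6 already carries the prenyl group, and C8 is read as an oxygen-bearing CH2 on C8a of a preformed 4-pyranone, acidic by vinylogy with the C4 carbonyl. One Claisen bond, C7–C8, then closes ring A with every substituent in place.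

## Retrosynthetic reasoning

Chromenone numbering of 19 is used for the corresponding atoms of all precursors.

The last bond cut is O8–benzyl, leading from 19 back to benzyl ether 18. The hydroquinone is thereby exposed only in the final operation, and a benzyl ether is the O8 mask that tolerates acid, acyl transfer, strong base and alkylation earlier on. The forward reaction has to cleave an aryl benzyl ether without reducing or protonating the prenyl alkene. This excludes ordinary hydrogenolysis and calls for a Lewis acid at low temperature with a cation trap.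

The O7–methyl bond is cut next, giving the 5,7-diol 17. In 17 the 5-hydroxyl is tied to the C4 carbonyl by a hydrogen bond and O8 is benzylated, so mild base and a methyl halide should reach O7 only. No protecting group is spent on the distinction.

Ring A of 17 is opened at C7–C8 to the racemic pyranonyl β-ketoester 16. This cut is preferred to C4a–C5 or C5–C6 because ring C, ring B and the O1–C8a bond stay intact in the precursor. There is then no question of which ring A oxygen becomes the ring oxygen. C8 is also the one ring A carbon that can act as a nucleophile while already carrying its oxygen. O5 and O7 arrive as ketone and ester carbonyls, C6 arrives with its prenyl group, and the stereocentre of 16 vanishes on aromatisation. The forward step needs a base that makes the C8 carbanion without adding to C2, and it must drive that carbanion onto an ester that is part of an enolised β-dicarbonyl unit. The risk of the route is concentrated here.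

The C6–prenyl bond of 16 is cut to the unsubstituted β-ketoester 14 and prenyl bromide 15. C6 of 14 is the most acidic carbon of the molecule, so alkylation there is regiospecific, which prenylation of a finished ring A would not be.

The C5–C6 bond of 14 is cut to the pyranone acid 10 and the malonate half-ester salt 11. The acid is activated as imidazolide 12. The magnesium enolate derived from 11 is a weakly basic carbon nucleophile. It is chosen over a lithium ester enolate, which would strip the acidic C8 protons of the pyranone and could add at C2.

Acid 10 is traced to its tert-butyl ester 9. The tert-butyl group allows the carboxyl to be freed by acid, because aqueous base would attack C2 and open the pyranone.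

Ring C of 9 is cut at O1–C2 and C2–C3, giving the triacylmethane 7. C2 is a one-carbon unit delivered by a formamide acetal to the benzylic CH2 of 7 (through enaminone 8), and the enol oxygen of the benzyloxyacetyl ketone then becomes O1. The central carbon of 7 is blocked and the aryl-flanked CH2 is the more acidic methylene, so C3 carries ring B and C8a carries the benzyloxymethyl group.

The C4–C4a bond of 7 is cut to β-ketoester 4 and acid chloride 6, to be joined by C-acylation of the magnesium chelate of 4. Compound 6 comes from the arylacetic acid 5. Compound 4 comes from benzyloxyacetyl chloride 1 and Meldrum's acid 2 through the acylated form 3. These are four commercial starting materials, and the O8 oxygen is present from the first step.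

## Alternatives that were turned down

Alternative 1: Ring C is cut at C3–C4 and O1–C2, giving the hexasubstituted salicylaldehyde A2 and the silylated arylalkyne A3. In the forward step [Cp*RhCl2]2 (trivalent rhodium) with Cu(OAc)2 as oxidant would activate the formyl C–H bond of A2, the alkyne would insert, and C–O bond formation would give the 2-silylchromenone A1. Desilylation and removal of both methoxymethyl groups would follow.
- For: it is convergent, it joins a finished ring A to ring B late, and O7 is already methylated, so no selective methylation is needed. On these points it is stronger than the chosen route.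
- Against: A2 is itself the hard part of the target, a benzene with six substituents including the prenyl group and three differently treated oxygens, and the disconnection does not say how to make it. The formyl group of A2 sits between two ortho substituents. Silicon rather than the ortho-methoxylated aryl group must end next to oxygen, against the usual preference of aryl groups. Decarbonylation of the acyl–rhodium intermediate competes. The end game removes two acetals with acid beside the prenyl group.
- Comparison: the chosen route writes the ring A pattern through the connectivity of an open chain and needs no hexasubstituted arene and no transition metal. It pays with a less precedented ring closure.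

Alternative 2: Ring C is cut at O1–C8a and C4–C4a, giving the silylaryl triflate A5 and the hydroxyacrylate A6. CsF would release the aryne from A5, the enolate oxygen of A6 would add at C8a, and the C4a anion would acylate on the ester to give chromenone A4.
- For: the step is metal-free and closes ring C in one operation. The methoxymethoxy group next to the aryne directs the oxygen nucleophile to the remote carbon, as required. It is more convergent than the chosen route.
- Against: A4 carries hydrogen at C8. After unmasking to A7 the C8 hydroxyl would still have to be introduced para to O5, for example with K2S2O8 in aqueous base. That is a low-yielding oxidation, and it would be run next to a prenyl alkene and a base-labile pyranone. A5 is a pentasubstituted arene with a prenyl group and needs a long preparation.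
- Comparison: the chosen route is longer on paper, but it brings O8 in from the first building block.

Alternative 3: Ring A is cut at C8–C8a, C7–C8, C5–C6 and C4a–C5, giving the pyranonyl diazoketone A8 and the ynol ether A9. Irradiation would trigger Wolff rearrangement to a pyranonylketene, cycloaddition with A9, opening of the cyclobutenone and six-electron closure onto C4a, giving A7.
- For: four bonds form in one step. The polarity of the ynol ether places prenyl at C6 and methoxyl at C7, and O5 and O7 emerge already differentiated. In bond economy and oxygen differentiation it is clearly stronger than the chosen route.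
- Against: C8 stems from the diazo carbon and ends as C–H, so the same late C8 hydroxylation as in alternative 2 is needed. The 4-pyranone chromophore absorbs and rearranges under irradiation. The closure must use the electron-poor C4a=C8a bond of a vinylogous ester. A9 is a volatile, labile ynol ether.
- Comparison: the chosen route delivers all six ring A substituents, including O8, by ground-state ionic chemistry.

Key step: step 8

Remark: 19 is achiral. The only stereocentre on the route (the chain carbon of 16 that becomes C6) is carried as the racemate and is erased in step 8.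

## Route

Step 1
Reactants: 1 benzyloxyacetyl chloride; 2 2,2-dimethyl-1,3-dioxane-4,6-dione (Meldrum's acid)
Product: 4 tert-butyl 4-(benzyloxy)-3-oxobutanoate, via acyl Meldrum's acid 3 (not isolated)
Conditions: pyridine, CH2Cl2, 0 °C → rt; dilute HCl wash; then t-BuOH, toluene, 90 °C
Reagents that add atoms: tert-butanol, CC(C)(C)O
Why: C-acylation of Meldrum's acid, then thermal loss of acetone and CO2 with capture by the alcohol (Oikawa–Yonemitsu β-ketoester synthesis); the tert-butyl ester is chosen so that the carboxyl can later be freed by acid.

Step 2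
Reactants: 5 (2,4,5-trimethoxyphenyl)acetic acid
Product: 6 (2,4,5-trimethoxyphenyl)acetyl chloride
Conditions: (COCl)2, cat. DMF, CH2Cl2, 0 °C → rt; evaporate
Reagents that add atoms: oxalyl chloride, O=C(Cl)C(=O)Cl
Why: Standard acid chloride formation through the catalytic chloroiminium species; the crude chloride is used at once.

Step 3
Reactants: 4 tert-butyl 4-(benzyloxy)-3-oxobutanoate; 6 (2,4,5-trimethoxyphenyl)acetyl chloride
Product: 7 tert-butyl 4-(benzyloxy)-3-oxo-2-[(2,4,5-trimethoxyphenyl)acetyl]butanoate
Conditions: MgCl2, pyridine, CH2Cl2, 0 °C → rt; cold dilute HCl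
Reagents that add atoms: none
Why: Rathke-type C-acylation: the magnesium chelate of the β-ketoester is acylated on carbon, not oxygen, and the enolised triacylmethane is carried on without chromatography.

Step 4
Reactants: 7 tert-butyl 4-(benzyloxy)-3-oxo-2-[(2,4,5-trimethoxyphenyl)acetyl]butanoate
Product: 9 tert-butyl 2-[(benzyloxy)methyl]-4-oxo-5-(2,4,5-trimethoxyphenyl)-4H-pyran-3-carboxylate, via enaminone 8 (not isolated)
Conditions: Me2NCH(OMe)2, toluene, rt → 90 °C
Reagents that add atoms: N,N-dimethylformamide dimethyl acetal, COC(OC)N(C)C
Why: Aminomethylenation of the aryl-flanked CH2, as in the enaminone route from deoxybenzoins to isoflavones, then addition–elimination by the enol oxygen with loss of dimethylamine closes the 4-pyranone; the central carbon of 7 is blocked and the benzyloxymethyl CH2 is far less acidic than the benzylic one.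

Step 5
Reactants: 9 tert-butyl 2-[(benzyloxy)methyl]-4-oxo-5-(2,4,5-trimethoxyphenyl)-4H-pyran-3-carboxylate
Product: 10 2-[(benzyloxy)methyl]-4-oxo-5-(2,4,5-trimethoxyphenyl)-4H-pyran-3-carboxylic acid
Conditions: CF3CO2H, anisole, CH2Cl2, 0 °C → rt
Reagents that add atoms: none
Why: Acidolysis of the tert-butyl ester with loss of isobutene; no nucleophile is present that could open the pyranone at C2, the benzyl and methyl ethers are stable, and anisole keeps the tert-butyl cation away from ring B.

Step 6
Reactants: 10 2-[(benzyloxy)methyl]-4-oxo-5-(2,4,5-trimethoxyphenyl)-4H-pyran-3-carboxylic acid; 11 potassium methyl malonate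
Product: 14 methyl 3-{2-[(benzyloxy)methyl]-4-oxo-5-(2,4,5-trimethoxyphenyl)-4H-pyran-3-yl}-3-oxopropanoate, via acyl imidazole 12 (not isolated), via acylmalonic half ester 13 (not isolated)
Conditions: CDI, THF, rt; then KO2CCH2CO2Me, MgCl2, Et3N, THF, rt → 45 °C; 1 M HCl
Reagents that add atoms: none
Why: Masamune–Brooks decarboxylative Claisen condensation: the magnesium enolate of the malonate half ester acylates on the imidazolide and loses CO2 on acidification; being soft and weakly basic, it neither removes the acidic C8 protons nor adds to C2 of the pyranone.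

Step 7
Reactants: 14 methyl 3-{2-[(benzyloxy)methyl]-4-oxo-5-(2,4,5-trimethoxyphenyl)-4H-pyran-3-yl}-3-oxopropanoate; 15 1-bromo-3-methylbut-2-ene (prenyl bromide)
Product: 16 racemic methyl 2-{[2-(benzyloxymethyl)-4-oxo-5-(2,4,5-trimethoxyphenyl)-4H-pyran-3-yl]carbonyl}-5-methylhex-4-enoate
Conditions: K2CO3, acetone, rt (1.0 equiv of bromide)
Reagents that add atoms: none
Why: SN2 C-alkylation of the β-ketoester enolate by a soft allylic bromide; weak base and one equivalent of bromide limit dialkylation, and the new stereocentre is formed as the racemate, which does not matter because it becomes an aromatic carbon in step 8.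

Step 8
Reactants: 16 racemic methyl 2-{[2-(benzyloxymethyl)-4-oxo-5-(2,4,5-trimethoxyphenyl)-4H-pyran-3-yl]carbonyl}-5-methylhex-4-enoate
Product: 17 8-(benzyloxy)-5,7-dihydroxy-6-(3-methylbut-2-enyl)-3-(2,4,5-trimethoxyphenyl)chromen-4-one
Conditions: LiN(i-Pr)2 (2.3 equiv), THF, −78 °C; DMPU, −78 °C → rt; aq. NH4Cl, then dilute HCl to pH 3–4
Reagents that add atoms: none
Why: The first equivalent of LiN(i-Pr)2 removes the C6–H of the β-ketoester and the second a C8–H of the benzyloxymethyl group, whose carbanion is a dienolate conjugated through C8a=C4a with the C4 carbonyl; on warming, C8 adds to the ester carbonyl C7 in a 6-(enolendo)-exo-trig Dieckmann closure of ring A, methoxide is expelled, and it removes the remaining C8–H so that the cyclic trione enolises to the 5,7-diphenoxide, which is protonated on work-up. The closest known reactions are Claisen condensations of the vinylogous carbanions of 2-alkyl-4-pyranones with esters and the base-induced Claisen folding of 3,5,7-triketo esters to acylphloroglucinols. No stereocentre is formed, and the racemic centre of 16 becomes the aromatic carbon C6. The selectivity needed is C-acylation at C8: C8 is the only carbon nucleophile that can reach C7 through a six-membered transition state, O-acylation through the C4 enolate oxygen would be reversible, and only the C-acylated product is drained irreversibly by aromatisation. DMPU loosens the lithium chelate of the β-ketoester enolate so that the ester can rotate to the side of C4a, and the amide base is too hindered to add to C2 of the pyranone. The benzyl ether on C8 should tolerate the delocalised carbanion, since 1,2-shifts of the Wittig kind need unstabilised carbanions.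

Step 9
Reactants: 17 8-(benzyloxy)-5,7-dihydroxy-6-(3-methylbut-2-enyl)-3-(2,4,5-trimethoxyphenyl)chromen-4-one
Product: 18 8-(benzyloxy)-5-hydroxy-7-methoxy-6-(3-methylbut-2-enyl)-3-(2,4,5-trimethoxyphenyl)chromen-4-one
Conditions: MeI (1.2 equiv), K2CO3 (1.5 equiv), acetone, rt
Reagents that add atoms: iodomethane, CI
Why: Williamson O-methylation; the 7-hydroxyl is the more acidic, vinylogous-acid phenol, while the 5-hydroxyl is held in a hydrogen bond to the C4 carbonyl and should stay free under these mild conditions.

Step 10
Reactants: 18 8-(benzyloxy)-5-hydroxy-7-methoxy-6-(3-methylbut-2-enyl)-3-(2,4,5-trimethoxyphenyl)chromen-4-one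
Product: 19 5,8-dihydroxy-7-methoxy-6-(3-methylbut-2-enyl)-3-(2,4,5-trimethoxyphenyl)chromen-4-one
Conditions: BCl3, C6HMe5, CH2Cl2, −78 °C; MeOH quench at −78 °C, then warm; work-up under argon
Reagents that add atoms: none
Why: Lewis-acid debenzylation of an aryl benzyl ether with pentamethylbenzene as a non-basic trap for the benzyl cation; the low temperature and the cold quench are meant to spare the prenyl alkene and the methyl ethers, and the 5-hydroxyl is tied up as its boron chelate during the reaction.

## Compound list

1 | benzyloxyacetyl chloride | O=C(Cl)COCc1ccccc1 | starting material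
2 | 2,2-dimethyl-1,3-dioxane-4,6-dione (Meldrum's acid) | CC1(C)OC(=O)CC(=O)O1 | starting material
3 | 5-[2-(benzyloxy)-1-hydroxyethylidene]-2,2-dimethyl-1,3-dioxane-4,6-dione | CC1(C)OC(=O)C(=C(O)COCc2ccccc2)C(=O)O1 | intermediate (not isolated)
4 | tert-butyl 4-(benzyloxy)-3-oxobutanoate | CC(C)(C)OC(=O)CC(=O)COCc1ccccc1 | intermediate
5 | (2,4,5-trimethoxyphenyl)acetic acid | COc1cc(OC)c(CC(=O)O)cc1OC | starting material
6 | (2,4,5-trimethoxyphenyl)acetyl chloride | COc1cc(OC)c(CC(=O)Cl)cc1OC | intermediate
7 | tert-butyl 4-(benzyloxy)-3-oxo-2-[(2,4,5-trimethoxyphenyl)acetyl]butanoate | CC(C)(C)OC(=O)C(C(=O)COCc1ccccc1)C(=O)Cc1cc(OC)c(OC)cc1OC | intermediate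
8 | tert-butyl 4-(benzyloxy)-2-[3-(dimethylamino)-2-(2,4,5-trimethoxyphenyl)prop-2-enoyl]-3-oxobutanoate (double-bond geometry not defined) | CC(C)(C)OC(=O)C(C(=O)COCc1ccccc1)C(=O)C(=CN(C)C)c1cc(OC)c(OC)cc1OC | intermediate (not isolated)
9 | tert-butyl 2-[(benzyloxy)methyl]-4-oxo-5-(2,4,5-trimethoxyphenyl)-4H-pyran-3-carboxylate | CC(C)(C)OC(=O)c1c(COCc2ccccc2)occ(-c2cc(OC)c(OC)cc2OC)c1=O | intermediate
10 | 2-[(benzyloxy)methyl]-4-oxo-5-(2,4,5-trimethoxyphenyl)-4H-pyran-3-carboxylic acid | OC(=O)c1c(COCc2ccccc2)occ(-c2cc(OC)c(OC)cc2OC)c1=O | intermediate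
11 | potassium methyl malonate (potassium 3-methoxy-3-oxopropanoate) | COC(=O)CC(=O)[O-].[K+] | starting material
12 | 2-[(benzyloxy)methyl]-3-(1H-imidazol-1-ylcarbonyl)-5-(2,4,5-trimethoxyphenyl)-4H-pyran-4-one | O=C(n1ccnc1)c1c(COCc2ccccc2)occ(-c2cc(OC)c(OC)cc2OC)c1=O | intermediate (not isolated)
13 | 2-{[2-(benzyloxymethyl)-4-oxo-5-(2,4,5-trimethoxyphenyl)-4H-pyran-3-yl]carbonyl}-3-methoxy-3-oxopropanoic acid (present as its magnesium salt) | COC(=O)C(C(=O)O)C(=O)c1c(COCc2ccccc2)occ(-c2cc(OC)c(OC)cc2OC)c1=O | intermediate (not isolated)
14 | methyl 3-{2-[(benzyloxy)methyl]-4-oxo-5-(2,4,5-trimethoxyphenyl)-4H-pyran-3-yl}-3-oxopropanoate | COC(=O)CC(=O)c1c(COCc2ccccc2)occ(-c2cc(OC)c(OC)cc2OC)c1=O | intermediate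
15 | 1-bromo-3-methylbut-2-ene (prenyl bromide) | CC(C)=CCBr | starting material
16 | racemic methyl 2-{[2-(benzyloxymethyl)-4-oxo-5-(2,4,5-trimethoxyphenyl)-4H-pyran-3-yl]carbonyl}-5-methylhex-4-enoate | COC(=O)C(CC=C(C)C)C(=O)c1c(COCc2ccccc2)occ(-c2cc(OC)c(OC)cc2OC)c1=O | intermediate
17 | 8-(benzyloxy)-5,7-dihydroxy-6-(3-methylbut-2-enyl)-3-(2,4,5-trimethoxyphenyl)chromen-4-one | COc1cc(OC)c(-c2coc3c(OCc4ccccc4)c(O)c(CC=C(C)C)c(O)c3c2=O)cc1OC | intermediate
18 | 8-(benzyloxy)-5-hydroxy-7-methoxy-6-(3-methylbut-2-enyl)-3-(2,4,5-trimethoxyphenyl)chromen-4-one | COc1cc(OC)c(-c2coc3c(OCc4ccccc4)c(OC)c(CC=C(C)C)c(O)c3c2=O)cc1OC | intermediate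
19 | 5,8-dihydroxy-7-methoxy-6-(3-methylbut-2-enyl)-3-(2,4,5-trimethoxyphenyl)chromen-4-one | COc1cc(OC)c(-c2coc3c(O)c(OC)c(CC=C(C)C)c(O)c3c2=O)cc1OC | target

## Step count and least certain steps

Total: 10 steps. Longest linear sequence: 9 steps (steps 1 and 3 to 10, from 1 and 2); step 2 is a one-step branch.

Step 8 (key step). The closure may stall at the dianion. The ester that must be attacked is conjugated with the β-ketoester enolate made by the first deprotonation, which lowers its electrophilicity. Lithium chelation also holds it on the side of C5 that points away from C4a, so rotation about C5–C6 has to precede attack. A slow closure leaves time for proton transfer to C2, reversible O-acylation and a 1,2-benzyl shift at the C8 carbanion.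

Fallback: the acyl donor is changed to a thioester and ring A is closed through an acylketene. The ketene is uncharged at C6, rotates freely about C5–C6 and is a far stronger electrophile. The fallback sets out from 10 (with 2 and 15) and returns at 17.
- Compound 2 would be opened with t-BuSH in refluxing toluene to 3-(tert-butylsulfanyl)-3-oxopropanoic acid (F1).
- Acid 10, activated as 12, would be condensed with the magnesium salt of F1 (made with Mg(OEt)2) to S-tert-butyl 3-{2-[(benzyloxy)methyl]-4-oxo-5-(2,4,5-trimethoxyphenyl)-4H-pyran-3-yl}-3-oxopropanethioate (F2).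
- F2 would be prenylated with 15 and K2CO3 in acetone to racemic S-tert-butyl 2-{[2-(benzyloxymethyl)-4-oxo-5-(2,4,5-trimethoxyphenyl)-4H-pyran-3-yl]carbonyl}-5-methylhex-4-enethioate (F3).
- AgO2CCF3 (monovalent silver) with i-Pr2NEt in THF would strip the thiolate from F3 and give the acylketene 2-{[2-(benzyloxymethyl)-4-oxo-5-(2,4,5-trimethoxyphenyl)-4H-pyran-3-yl]carbonyl}-5-methylhexa-1,4-dien-1-one (F4).
- The amine-generated C8 dienol of F4 would add to the ketene carbon C7, and tautomerisation would give 17.

Step 4. The amide acetal may O-methylate the strongly acidic enol of 7 or condense at the benzyloxymethyl CH2 instead of the benzylic CH2. The methanol and dimethylamine released may also cleave an acyl group from the triacylmethane by retro-Claisen reaction.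

Fallback: the one-carbon unit is placed on the arylacetic acid before the acylation, so that no amide acetal meets a triacylmethane and the position of C2 is fixed by construction. The fallback sets out from 5 and 4 and returns at 9.
- Acid 5 would be esterified (MeOH, H2SO4) to methyl (2,4,5-trimethoxyphenyl)acetate (F5).
- F5 would be formylated (NaH, HCO2Me, THF) to methyl 3-oxo-2-(2,4,5-trimethoxyphenyl)propanoate (F6), present largely as its enol.
- F6 would be O-methylated (Me2SO4, K2CO3, acetone) to methyl (2E)-3-methoxy-2-(2,4,5-trimethoxyphenyl)prop-2-enoate (F7).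
- F7 would be saponified (LiOH, THF–H2O) to (2E)-3-methoxy-2-(2,4,5-trimethoxyphenyl)prop-2-enoic acid (F8).
- F8 would be converted with (COCl)2 and catalytic DMF into (2E)-3-methoxy-2-(2,4,5-trimethoxyphenyl)prop-2-enoyl chloride (F9).
- C-Acylation of 4 with F9 (MgCl2, pyridine, CH2Cl2) would give tert-butyl 4-(benzyloxy)-2-[(2E)-3-methoxy-2-(2,4,5-trimethoxyphenyl)prop-2-enoyl]-3-oxobutanoate (F10).
- The enol oxygen of F10 would displace methoxide by conjugate addition–elimination and close the pyranone 9.

Step 6. Acyl transfer from 12 to the magnesium malonate may be slow, because the carbonyl carbon is flanked by the C4 carbonyl and the benzyloxymethyl group. A slow coupling leaves time for imidazole to add at C2 of the pyranone and for hydrolysis back to 10 on work-up.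

Fallback: a more reactive acyl donor is used, and the ester is delivered by acylketene methanolysis, which does not involve attack at the hindered carbonyl in the second stage. The fallback sets out from 10 (with 2) and returns at 14.
- Acid 10 would be converted under neutral conditions with 1-chloro-N,N,2-trimethylprop-1-en-1-amine into 2-[(benzyloxy)methyl]-4-oxo-5-(2,4,5-trimethoxyphenyl)-4H-pyran-3-carbonyl chloride (F11).
- F11 would acylate 2 (pyridine, CH2Cl2, 0 °C) to 5-[{2-[(benzyloxy)methyl]-4-oxo-5-(2,4,5-trimethoxyphenyl)-4H-pyran-3-yl}(hydroxy)methylidene]-2,2-dimethyl-1,3-dioxane-4,6-dione (F12).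
- Heating F12 with MeOH in toluene would give 14 with loss of acetone and CO2.

Step 10. The HCl–BCl3 pair may protonate the prenyl double bond. The tertiary cation would then close onto O5 to a chroman or pick up chloride. Cleavage of the 7-methyl ether is a lesser risk.

Fallback: the benzyl–oxygen bond is cleaved by silane transfer hydrogenolysis, with no acid present. The fallback sets out from 18 and returns at 19.
- Pd(OAc)2 (divalent palladium), Et3SiH and Et3N in CH2Cl2 at rt cleave aryl benzyl ethers while sparing isolated trisubstituted alkenes. The expected product is 5-hydroxy-7-methoxy-6-(3-methylbut-2-enyl)-8-[(triethylsilyl)oxy]-3-(2,4,5-trimethoxyphenyl)chromen-4-one (F13).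
- The silyl ether of F13 would be hydrolysed with K2CO3 in MeOH under argon to 19.

## Further compounds

F1 | step 8 | 3-(tert-butylsulfanyl)-3-oxopropanoic acid | CC(C)(C)SC(=O)CC(=O)O
F2 | step 8 | S-tert-butyl 3-{2-[(benzyloxy)methyl]-4-oxo-5-(2,4,5-trimethoxyphenyl)-4H-pyran-3-yl}-3-oxopropanethioate | CC(C)(C)SC(=O)CC(=O)c1c(COCc2ccccc2)occ(-c2cc(OC)c(OC)cc2OC)c1=O
F3 | step 8 | racemic S-tert-butyl 2-{[2-(benzyloxymethyl)-4-oxo-5-(2,4,5-trimethoxyphenyl)-4H-pyran-3-yl]carbonyl}-5-methylhex-4-enethioate | CC(C)(C)SC(=O)C(CC=C(C)C)C(=O)c1c(COCc2ccccc2)occ(-c2cc(OC)c(OC)cc2OC)c1=O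
F4 | step 8 | 2-{[2-(benzyloxymethyl)-4-oxo-5-(2,4,5-trimethoxyphenyl)-4H-pyran-3-yl]carbonyl}-5-methylhexa-1,4-dien-1-one | O=C=C(CC=C(C)C)C(=O)c1c(COCc2ccccc2)occ(-c2cc(OC)c(OC)cc2OC)c1=O
F5 | step 4 | methyl (2,4,5-trimethoxyphenyl)acetate | COC(=O)Cc1cc(OC)c(OC)cc1OC
F6 | step 4 | methyl 3-oxo-2-(2,4,5-trimethoxyphenyl)propanoate (racemic, largely enolised) | COC(=O)C(C=O)c1cc(OC)c(OC)cc1OC
F7 | step 4 | methyl (2E)-3-methoxy-2-(2,4,5-trimethoxyphenyl)prop-2-enoate | CO/C=C(/C(=O)OC)c1cc(OC)c(OC)cc1OC
F8 | step 4 | (2E)-3-methoxy-2-(2,4,5-trimethoxyphenyl)prop-2-enoic acid | CO/C=C(/C(=O)O)c1cc(OC)c(OC)cc1OC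
F9 | step 4 | (2E)-3-methoxy-2-(2,4,5-trimethoxyphenyl)prop-2-enoyl chloride | CO/C=C(/C(=O)Cl)c1cc(OC)c(OC)cc1OC
F10 | step 4 | tert-butyl 4-(benzyloxy)-2-[(2E)-3-methoxy-2-(2,4,5-trimethoxyphenyl)prop-2-enoyl]-3-oxobutanoate | CO/C=C(/C(=O)C(C(=O)COCc1ccccc1)C(=O)OC(C)(C)C)c1cc(OC)c(OC)cc1OC
F11 | step 6 | 2-[(benzyloxy)methyl]-4-oxo-5-(2,4,5-trimethoxyphenyl)-4H-pyran-3-carbonyl chloride | O=C(Cl)c1c(COCc2ccccc2)occ(-c2cc(OC)c(OC)cc2OC)c1=O
F12 | step 6 | 5-[{2-[(benzyloxy)methyl]-4-oxo-5-(2,4,5-trimethoxyphenyl)-4H-pyran-3-yl}(hydroxy)methylidene]-2,2-dimethyl-1,3-dioxane-4,6-dione | CC1(C)OC(=O)C(=C(O)c2c(COCc3ccccc3)occ(-c3cc(OC)c(OC)cc3OC)c2=O)C(=O)O1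
F13 | step 10 | 5-hydroxy-7-methoxy-6-(3-methylbut-2-enyl)-8-[(triethylsilyl)oxy]-3-(2,4,5-trimethoxyphenyl)chromen-4-one | CC[Si](CC)(CC)Oc1c(OC)c(CC=C(C)C)c(O)c2c1occ(-c1cc(OC)c(OC)cc1OC)c2=O
A1 | alternative 1 | 7-methoxy-5,8-bis(methoxymethoxy)-6-(3-methylbut-2-enyl)-3-(2,4,5-trimethoxyphenyl)-2-(trimethylsilyl)chromen-4-one | COCOc1c(CC=C(C)C)c(OC)c(OCOC)c2oc([Si](C)(C)C)c(-c3cc(OC)c(OC)cc3OC)c(=O)c12
A2 | alternative 1 | 2-hydroxy-4-methoxy-3,6-bis(methoxymethoxy)-5-(3-methylbut-2-enyl)benzaldehyde | O=Cc1c(O)c(OCOC)c(OC)c(CC=C(C)C)c1OCOC
A3 | alternative 1 | trimethyl[(2,4,5-trimethoxyphenyl)ethynyl]silane | COc1cc(OC)c(C#C[Si](C)(C)C)cc1OC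
A4 | alternative 2 | 7-methoxy-5-(methoxymethoxy)-6-(3-methylbut-2-enyl)-3-(2,4,5-trimethoxyphenyl)chromen-4-one | COCOc1c(CC=C(C)C)c(OC)cc2occ(-c3cc(OC)c(OC)cc3OC)c(=O)c12
A5 | alternative 2 | 5-methoxy-3-(methoxymethoxy)-4-(3-methylbut-2-enyl)-2-(trimethylsilyl)phenyl trifluoromethanesulfonate | COCOc1c(CC=C(C)C)c(OC)cc(OS(=O)(=O)C(F)(F)F)c1[Si](C)(C)C
A6 | alternative 2 | methyl (2Z)-3-hydroxy-2-(2,4,5-trimethoxyphenyl)prop-2-enoate | O/C=C(\C(=O)OC)c1cc(OC)c(OC)cc1OC
A7 | alternative 3 | 5-hydroxy-7-methoxy-6-(3-methylbut-2-enyl)-3-(2,4,5-trimethoxyphenyl)chromen-4-one | COc1cc(OC)c(-c2coc3cc(OC)c(CC=C(C)C)c(O)c3c2=O)cc1OC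
A8 | alternative 3 | 2-(diazoacetyl)-5-(2,4,5-trimethoxyphenyl)-4H-pyran-4-one | [N-]=[N+]=CC(=O)c1cc(=O)c(-c2cc(OC)c(OC)cc2OC)co1
A9 | alternative 3 | 1-methoxy-5-methylhex-4-en-1-yne | COC#CCC=C(C)C
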